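**Strategy.** Ring A is taken apart at C4a–C5 and C8–C8a. Its three adjacent oxygens (C7–OH, C8–OMe, C8a–O1) correspond to a 2-methoxycyclohexane-1,3-dione one dehydrogenation short of the phenol. C8a is treated as the carbonyl carbon of a δ-lactone that already contains O1, C2, C3, C4, C4a and the C3 stereocentre. In one operation the lactone enolate adds to methoxymethyl vinyl ketone, the new ketone enolate is acylated by the lactone carbonyl, and acid returns the expelled alcohol to C8a, giving the bicyclic vinylogous ester. The precursor is the (5S)-5-aryl-δ-valerolactone whose ring B phenol is masked as a benzyl ether; it comes from an auxiliary-controlled Michael addition.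

Key step: step 12

**Remarks on the chemistry**
- Chroman locants are O1, C2, C3, C4, C4a, C5–C8, C8a; ring A is the fused benzene ring, ring B the 3-aryl group (primed locants). Ar = 3-(benzyloxy)-2,4,5-trimethoxyphenyl.
- Metalated forms of a reactant (aryllithium, enolates) and species that exist only within one operation (tetrahedral adducts, the keto tautomer of a phenol) are treated as reactive forms and carry no number.
- A 2-benzyloxy-1,3,4-trimethoxybenzene offers two electronically equal free positions, so the ring B carbon is introduced while the future O3′ is still a meta-directing formyl group.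
- The two ends of the lactone chain are differentiated from the start (imide against tert-butyl ester), so no selective oxidation of a diol is needed.
- The stereocentre keeps the descriptor S from step 8 to the target, because the ranking (oxygen-bearing carbon > aryl > CH2 > H) does not change.

**Step 1**
Reactants: 1 1,2,4-trimethoxybenzene
Product: 2 2,3,6-trimethoxybenzaldehyde
Conditions: n-BuLi, THF, 0 °C to rt; DMF, 0 °C; 1 M HCl
Reagents that add atoms: N,N-dimethylformamide, `CN(C)C=O`
Why: Directed ortho-metalation should remove the C3 proton, which lies between two methoxy groups, and the aryllithium is formylated by DMF.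

**Step 2**
Reactants: 2 2,3,6-trimethoxybenzaldehyde
Product: 3 3-bromo-2,5,6-trimethoxybenzaldehyde
Conditions: NBS, MeCN, 0 °C to rt
Reagents that add atoms: N-bromosuccinimide, `O=C1CCC(=O)N1Br`
Why: In this electrophilic aromatic bromination C5 of 2 is ortho to the 6-methoxy, para to the 2-methoxy and meta to the formyl group, so all directing effects converge on the carbon that becomes C1′, while C4 (para to the formyl group) is deactivated.

**Step 3**
Reactants: 3 3-bromo-2,5,6-trimethoxybenzaldehyde
Product: 5 3-bromo-2,5,6-trimethoxyphenol, via aryl formate 4 (not isolated)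
Conditions: mCPBA, CH2Cl2, 0 °C to rt; then MeOH, Et3N (cat.), rt
Reagents that add atoms: 3-chloroperoxybenzoic acid, `OOC(=O)c1cccc(Cl)c1`
Why: In this Baeyer–Villiger (Dakin-type) oxidation the electron-rich aryl group migrates to give the aryl formate, whose methanolysis exchanges the formyl carbon for the oxygen that becomes O3′.

**Step 4**
Reactants: 5 3-bromo-2,5,6-trimethoxyphenol
Product: 6 3-(benzyloxy)-1-bromo-2,4,5-trimethoxybenzene
Conditions: BnBr, K2CO3, DMF, rt
Reagents that add atoms: benzyl bromide, `BrCc1ccccc1`
Why: Williamson etherification of the phenoxide installs a benzyl ether that should tolerate the bases, hydride and Lewis acids ahead and leaves by hydrogenolysis at the end.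

**Step 5**
Reactants: 6 3-(benzyloxy)-1-bromo-2,4,5-trimethoxybenzene; 7 tert-butyl acetate
Product: 8 tert-butyl Ar-acetate
Conditions: LiN(SiMe3)2, Pd(dba)2 (cat.), P(t-Bu)3 (cat.), toluene, rt
Reagents that add atoms: none
Why: Palladium-catalysed α-arylation of an ester enolate (Buchwald–Hartwig type) proceeds by oxidative addition of the bromide to zerovalent palladium, transmetalation with the lithium enolate of 7 and reductive elimination, and the tert-butyl ester suppresses Claisen self-condensation.

**Step 6**
Reactants: 8 tert-butyl Ar-acetate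
Product: 9 Ar-acetic acid
Conditions: TFA, CH2Cl2, 0 °C to rt
Reagents that add atoms: none
Why: Acidolysis of the tert-butyl ester with loss of 2-methylpropene should leave the aryl benzyl ether intact at this temperature.

**Step 7**
Reactants: 9 Ar-acetic acid; 10 (4S)-4-benzyl-1,3-oxazolidin-2-one
Product: 12 (4S)-4-benzyl-3-(Ar-acetyl)-1,3-oxazolidin-2-one, via mixed pivalic anhydride 11 (not isolated)
Conditions: PivCl, Et3N, THF, −20 °C; then 10, LiCl, rt
Reagents that add atoms: none
Why: N-Acylation through the mixed anhydride under LiCl/Et3N activation should occur at the less hindered arylacetyl carbonyl without a strong base.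

**Step 8**
Reactants: 12 (4S)-4-benzyl-3-(Ar-acetyl)-1,3-oxazolidin-2-one; 13 tert-butyl acrylate
Product: 14 tert-butyl (4S)-4-Ar-5-[(4S)-4-benzyl-2-oxo-1,3-oxazolidin-3-yl]-5-oxopentanoate
Conditions: TiCl3(O-i-Pr) (from TiCl4 and Ti(O-i-Pr)4, 3:1), i-Pr2NEt, CH2Cl2, 0 °C; then 13, 0 °C
Reagents that add atoms: none
Why: In this Evans titanium-enolate Michael addition the chelated Z-enolate should add to the acrylate on the face opposite the C4 benzyl group of the auxiliary, which sets the future C3 stereocentre as S.

**Step 9**
Reactants: 14 tert-butyl (4S)-4-Ar-5-[(4S)-4-benzyl-2-oxo-1,3-oxazolidin-3-yl]-5-oxopentanoate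
Product: 16 (5S)-5-Ar-oxan-2-one, via hydroxy ester 15 (not isolated)
Conditions: LiBH4, MeOH (1 equiv), THF, 0 °C; aqueous work-up; then TsOH·H2O (cat.), toluene, 80 °C
Reagents that add atoms: none
Why: Reductive cleavage of the activated imide carbonyl frees the auxiliary and spares the tert-butyl ester, and acid-catalysed lactonisation then closes the δ-lactone; the stereocentre is not α to the remaining carbonyl and should be untouched.

**Step 10**
Reactants: 17 methoxyacetyl chloride
Product: 18 N,2-dimethoxy-N-methylacetamide
Conditions: MeNH(OMe)·HCl, pyridine, CH2Cl2, 0 °C to rt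
Reagents that add atoms: N,O-dimethylhydroxylamine hydrochloride, `CNOC.Cl`
Why: Acylation of the hydroxylamine by the acid chloride gives the Weinreb amide.

**Step 11**
Reactants: 18 N,2-dimethoxy-N-methylacetamide; 19 vinylmagnesium bromide
Product: 20 1-methoxybut-3-en-2-one
Conditions: THF, −78 to 0 °C; inverse quench into cold 1 M HCl; used as a cold, BHT-stabilised solution
Reagents that add atoms: none
Why: In this Weinreb ketone synthesis the chelated adduct stops at single addition, and the inverse acidic quench protonates the liberated amine before it can add to the enone.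

**Step 12**
Reactants: 16 (5S)-5-Ar-oxan-2-one; 20 1-methoxybut-3-en-2-one
Product: 23 (3S)-3-Ar-8-methoxy-2,3,4,4a,5,6-hexahydro-7H-chromen-7-one (C4a epimers), via keto lactone 21 (not isolated), via hydroxy dione 22 (not isolated)
Conditions: LiN(i-Pr)2, THF, −78 °C; 20 (dilute, slow addition), −78 °C; KOt-Bu, −78 to 0 °C; 1 M HCl quench; then TsOH·H2O (cat.), toluene, 60 °C
Reagents that add atoms: none
Why: Proposed new method: the lithium enolate of 16 should add in the conjugate sense to 20 to form C4a–C5; alkoxide-mediated proton exchange moves the ketone enolate to the methoxy-bearing carbon, which attacks the lactone carbonyl to form C8–C8a, the tetrahedral adduct ejects the C2 alkoxide, and deprotonation of the resulting 2-methoxy-1,3-dione makes the sequence irreversible, after which acid lets the freed primary alcohol add to C8a and lose water. The closest known reaction type is the Michael–Claisen annulation of ester enolates with vinyl ketones to cyclohexane-1,3-diones, joined to acid-catalysed enol-ether formation from a 1,3-dione and an alcohol; the use of a lactone, whose leaving alkoxide stays tethered and returns, is the untested part. Ring A closes by a 6-(enolendo)-exo-trig Claisen attack of C8 on C8a, and the pyran ring is re-formed by 6-exo-trig hemiketalisation of O1 on C8a followed by dehydration toward the conjugated C8=C8a position. The only new stereocentre, C4a, is uncontrolled and becomes sp2 on aromatisation, while C3 is not α to any carbonyl and keeps its configuration. The step needs conjugate instead of carbonyl addition (an unsubstituted β-carbon, reversible aldolate formation and the drain into the dione enolate favour it), Claisen closure through C8 and not C6 (six- against four-membered ring), and attack of the alcohol on C8a and not C7 (six-membered against bridged eight-membered ring).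

**Step 13**
Reactants: 23 (3S)-3-Ar-8-methoxy-2,3,4,4a,5,6-hexahydro-7H-chromen-7-one
Product: 25 (3S)-3-Ar-8-methoxy-3,4-dihydro-2H-chromen-7-ol, via silyl dienol ether 24 (not isolated)
Conditions: LiN(i-Pr)2, THF, −78 °C; TMSCl; then Pd(OAc)2 (1.05 equiv), MeCN, rt
Reagents that add atoms: none
Why: In this Saegusa–Ito dehydrogenation kinetic deprotonation at C6 (Stork–Danheiser regiochemistry) and silylation give the cross-conjugated dienol ether, divalent palladium converts it to the cyclohexa-2,5-dienone, and this keto tautomer should enolise through C4a–H to the C7 phenol, which removes the C4a stereocentre.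

**Step 14**
Reactants: 25 (3S)-3-Ar-8-methoxy-3,4-dihydro-2H-chromen-7-ol
Product: 26 (3S)-3-(3-hydroxy-2,4,5-trimethoxyphenyl)-8-methoxy-3,4-dihydro-2H-chromen-7-ol
Conditions: H2 (1 atm), 10% Pd/C, EtOAc–MeOH, rt
Reagents that add atoms: none
Why: Catalytic hydrogenolysis should cleave only the O-benzyl bond, since the chroman ether, the methyl ethers and the C3 stereocentre are inert under these conditions.

**Compound list**

1 | 1,2,4-trimethoxybenzene | `COc1ccc(OC)c(OC)c1` | starting material
2 | 2,3,6-trimethoxybenzaldehyde | `COc1ccc(OC)c(C=O)c1OC` | intermediate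
3 | 3-bromo-2,5,6-trimethoxybenzaldehyde | `COc1cc(Br)c(OC)c(C=O)c1OC` | intermediate
4 | 3-bromo-2,5,6-trimethoxyphenyl formate | `COc1cc(Br)c(OC)c(OC=O)c1OC` | intermediate
5 | 3-bromo-2,5,6-trimethoxyphenol | `COc1cc(Br)c(OC)c(O)c1OC` | intermediate
6 | 3-(benzyloxy)-1-bromo-2,4,5-trimethoxybenzene | `COc1cc(Br)c(OC)c(OCc2ccccc2)c1OC` | intermediate
7 | tert-butyl acetate | `CC(=O)OC(C)(C)C` | starting material
8 | tert-butyl [3-(benzyloxy)-2,4,5-trimethoxyphenyl]acetate | `COc1cc(CC(=O)OC(C)(C)C)c(OC)c(OCc2ccccc2)c1OC` | intermediate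
9 | [3-(benzyloxy)-2,4,5-trimethoxyphenyl]acetic acid | `COc1cc(CC(=O)O)c(OC)c(OCc2ccccc2)c1OC` | intermediate
10 | (4S)-4-benzyl-1,3-oxazolidin-2-one | `O=C1N[C@@H](Cc2ccccc2)CO1` | starting material
11 | [3-(benzyloxy)-2,4,5-trimethoxyphenyl]acetic 2,2-dimethylpropanoic anhydride | `COc1cc(CC(=O)OC(=O)C(C)(C)C)c(OC)c(OCc2ccccc2)c1OC` | intermediate
12 | (4S)-4-benzyl-3-{[3-(benzyloxy)-2,4,5-trimethoxyphenyl]acetyl}-1,3-oxazolidin-2-one | `COc1cc(CC(=O)N2[C@@H](Cc3ccccc3)COC2=O)c(OC)c(OCc2ccccc2)c1OC` | intermediate
13 | tert-butyl acrylate (tert-butyl prop-2-enoate) | `C=CC(=O)OC(C)(C)C` | starting material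
14 | tert-butyl (4S)-4-[3-(benzyloxy)-2,4,5-trimethoxyphenyl]-5-[(4S)-4-benzyl-2-oxo-1,3-oxazolidin-3-yl]-5-oxopentanoate | `COc1cc([C@H](CCC(=O)OC(C)(C)C)C(=O)N2[C@@H](Cc3ccccc3)COC2=O)c(OC)c(OCc2ccccc2)c1OC` | intermediate
15 | tert-butyl (4S)-4-[3-(benzyloxy)-2,4,5-trimethoxyphenyl]-5-hydroxypentanoate | `COc1cc([C@H](CCC(=O)OC(C)(C)C)CO)c(OC)c(OCc2ccccc2)c1OC` | intermediate
16 | (5S)-5-[3-(benzyloxy)-2,4,5-trimethoxyphenyl]oxan-2-one | `COc1cc([C@H]2COC(=O)CC2)c(OC)c(OCc2ccccc2)c1OC` | intermediate
17 | methoxyacetyl chloride | `COCC(=O)Cl` | starting material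
18 | N,2-dimethoxy-N-methylacetamide | `COCC(=O)N(C)OC` | intermediate
19 | vinylmagnesium bromide | `C=C[Mg]Br` | starting material
20 | 1-methoxybut-3-en-2-one | `COCC(=O)C=C` | intermediate
21 | (5S)-5-[3-(benzyloxy)-2,4,5-trimethoxyphenyl]-3-(4-methoxy-3-oxobutyl)oxan-2-one (C3 epimers) | `COc1cc([C@H]2COC(=O)C(CCC(=O)COC)C2)c(OC)c(OCc2ccccc2)c1OC` | intermediate
22 | 4-{(2S)-2-[3-(benzyloxy)-2,4,5-trimethoxyphenyl]-3-hydroxypropyl}-2-methoxycyclohexane-1,3-dione (C4 epimers, drawn as the diketone) | `COc1cc([C@@H](CO)CC2CCC(=O)C(OC)C2=O)c(OC)c(OCc2ccccc2)c1OC` | intermediate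
23 | (3S)-3-[3-(benzyloxy)-2,4,5-trimethoxyphenyl]-8-methoxy-2,3,4,4a,5,6-hexahydro-7H-chromen-7-one (C4a epimers) | `COc1cc([C@H]2COC3=C(OC)C(=O)CCC3C2)c(OC)c(OCc2ccccc2)c1OC` | intermediate
24 | {[(3S)-3-[3-(benzyloxy)-2,4,5-trimethoxyphenyl]-8-methoxy-3,4,4a,5-tetrahydro-2H-chromen-7-yl]oxy}trimethylsilane (C4a epimers) | `COc1cc([C@H]2COC3=C(OC)C(O[Si](C)(C)C)=CCC3C2)c(OC)c(OCc2ccccc2)c1OC` | intermediate
25 | (3S)-3-[3-(benzyloxy)-2,4,5-trimethoxyphenyl]-8-methoxy-3,4-dihydro-2H-chromen-7-ol | `COc1cc([C@H]2COc3c(ccc(O)c3OC)C2)c(OC)c(OCc2ccccc2)c1OC` | intermediate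
26 | (3S)-3-(3-hydroxy-2,4,5-trimethoxyphenyl)-8-methoxy-3,4-dihydro-2H-chromen-7-ol | `COc1cc([C@H]2COc3c(ccc(O)c3OC)C2)c(OC)c(O)c1OC` | target

**Step count.** Total: 14 steps. Longest linear sequence: 12 steps (steps 1–9, 12, 13, 14); steps 10 and 11 form the two-step side branch to the enone.

**Steps most likely to fail**

1. Step 12 (proposed new method). The enolate may add to the ketone carbonyl or start anionic oligomerisation of the enone faster than it adds in the conjugate sense, or the Claisen closure may stall so that the adduct reverts by retro-Michael cleavage. The fallback uses known reactions in separate stages and sets out from lactone 16. LiN(i-Pr)2 and TBSCl in THF at −78 °C would give the silyl ketene acetal tert-butyl({(3S)-3-[3-(benzyloxy)-2,4,5-trimethoxyphenyl]-3,4-dihydro-2H-pyran-6-yl}oxy)dimethylsilane F1. Mukaiyama–Michael addition of this neutral nucleophile to enone 20 with TiCl4 in CH2Cl2 at −78 °C, followed by aqueous work-up, would give keto lactone 21, now isolated and purified. KOt-Bu in THF at 0 °C would then effect the Dieckmann-type Claisen closure to hydroxy dione 22, and TsOH in toluene would cyclodehydrate it. The fallback comes back to the route at 23.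

2. Step 8. The stabilised arylacetyl enolate may add slowly while the acrylate oligomerises, and epimerisation of the acidic α-aryl centre may erode the diastereomer ratio. The fallback sets out from imide 12. Alkylation of its sodium enolate (NaN(SiMe3)2, THF, −78 °C) with allyl bromide would give (4S)-4-benzyl-3-{(2S)-2-[3-(benzyloxy)-2,4,5-trimethoxyphenyl]pent-4-enoyl}-1,3-oxazolidin-2-one F2, with the same facial control. LiBH4 would remove the auxiliary to give (2S)-2-[3-(benzyloxy)-2,4,5-trimethoxyphenyl]pent-4-en-1-ol F3. Hydroboration with 9-BBN and NaOH/H2O2 work-up would give (2S)-2-[3-(benzyloxy)-2,4,5-trimethoxyphenyl]pentane-1,5-diol F4. TEMPO with PhI(OAc)2 should then oxidise the less hindered primary alcohol and the derived lactol. The fallback comes back to the route at lactone 16.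

3. Step 13. The silyl dienol ether may lose silicon by protonation and return the ketone instead of undergoing β-hydride elimination, or the palladium salt may be consumed unproductively by the electron-rich substrate. The fallback replaces the palladium-mediated dehydrosilylation by a chalcogen oxidation–elimination and sets out from 23. The kinetic lithium enolate would be trapped with PhSeCl at −78 °C to give (3S)-3-[3-(benzyloxy)-2,4,5-trimethoxyphenyl]-8-methoxy-6-(phenylselanyl)-2,3,4,4a,5,6-hexahydro-7H-chromen-7-one F5. Oxidation with one equivalent of mCPBA at −78 °C and warming in the presence of i-Pr2NH would bring about selenoxide syn-elimination and enolisation. The fallback comes back to the route at phenol 25.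

**Further compounds**

F1 | step 12 | tert-butyl({(3S)-3-[3-(benzyloxy)-2,4,5-trimethoxyphenyl]-3,4-dihydro-2H-pyran-6-yl}oxy)dimethylsilane | `COc1cc([C@H]2COC(O[Si](C)(C)C(C)(C)C)=CC2)c(OC)c(OCc2ccccc2)c1OC`
F2 | step 8 | (4S)-4-benzyl-3-{(2S)-2-[3-(benzyloxy)-2,4,5-trimethoxyphenyl]pent-4-enoyl}-1,3-oxazolidin-2-one | `COc1cc([C@H](CC=C)C(=O)N2[C@@H](Cc3ccccc3)COC2=O)c(OC)c(OCc2ccccc2)c1OC`
F3 | step 8 | (2S)-2-[3-(benzyloxy)-2,4,5-trimethoxyphenyl]pent-4-en-1-ol | `COc1cc([C@H](CC=C)CO)c(OC)c(OCc2ccccc2)c1OC`
F4 | step 8 | (2S)-2-[3-(benzyloxy)-2,4,5-trimethoxyphenyl]pentane-1,5-diol | `COc1cc([C@H](CCCO)CO)c(OC)c(OCc2ccccc2)c1OC`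
F5 | step 13 | (3S)-3-[3-(benzyloxy)-2,4,5-trimethoxyphenyl]-8-methoxy-6-(phenylselanyl)-2,3,4,4a,5,6-hexahydro-7H-chromen-7-one | `COc1cc([C@H]2COC3=C(OC)C(=O)C([Se]c4ccccc4)CC3C2)c(OC)c(OCc2ccccc2)c1OC`
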